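**Retrosynthetic overview**
- The tetronic acid is closed last by Dieckmann condensation of an (S)-α-propanoyloxy ester. Its stereocentre comes from methyl (S)-glycidate, opened at CH2 by an (E,E,E)-trienyl organometallic.
- The trienyl iodide comes from hydrozirconation/iodination of a methyl-capped dienyne. The dienyne comes from Sonogashira coupling of propyne with a dienyl chloride, itself made by hydrozirconation/Negishi coupling of a pent-3-ynyl bis-furan with (E)-1,2-dichloroethene.
- Key disconnection: both furan rings and the CH2 bridge of the bis-furan are made in one flask from two acyclic pieces, 2-ethynylbut-3-yne-1,2-diol and a (Z)-3-iodoallylic alcohol.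
- The diynediol comes from ethyl glycolate and ethynylmagnesium bromide. The iodoallylic alcohol comes from propargyl alcohol by copper-catalysed carbomagnesiation/iodination.
- Ring order: terminal furan, then central furan in the same operation; tetronic acid last.

Assumption: 5-bromopent-2-yne, propyne, Cp2Zr(H)Cl and methyl (2S)-oxirane-2-carboxylate are taken as purchasable; equivalents and temperatures are indicative.

**Step 1**
Reactants: 1 ethyl 2-hydroxyacetate; 2 ethynylmagnesium bromide
Product: 3 2-ethynylbut-3-yne-1,2-diol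
Conditions: 2 (3.5 equiv, 0.5 M in THF), THF, 0 °C to rt; aq NH4Cl
Reagents that add atoms: none
Why: Twofold 1,2-addition of the alkynyl Grignard reagent to the ester (the first equivalent only deprotonates the hydroxyl) gives the tertiary diethynylcarbinol, the standard ester-to-dialkynylcarbinol Grignard reaction; the product is achiral and its two alkynes are equivalent.

**Step 2**
Reactants: 4 prop-2-yn-1-ol; 5 5-bromopent-2-yne
Product: 8 (2Z)-2-(iodomethylidene)hept-5-yn-1-ol, via pent-3-yn-1-ylmagnesium bromide 6 (not isolated), via alkenylmagnesium alkoxide 7 (not isolated)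
Conditions: 5, Mg, THF; then 4 (0.4 equiv), CuI (10 mol %), Et2O–THF, −10 °C to rt; then I2, −40 to 0 °C
Reagents that add atoms: iodine, II
Why: Hydroxyl-directed copper-catalysed anti-carbomagnesiation of the propargylic alkoxide (Duboudin–Jousseaume reaction) puts the alkyl group on C2 and magnesium on C3 inside a five-membered chelate, so that iodinolysis with retention gives the iodide cis to CH2OH (2Z).

**Step 3**
Reactants: 3 2-ethynylbut-3-yne-1,2-diol; 8 (2Z)-2-(iodomethylidene)hept-5-yn-1-ol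
Product: 11 2-(furan-3-ylmethyl)-4-(pent-3-yn-1-yl)furan, via 3-ethynylfuran 9 (not isolated), via Z-enynol 10 (not isolated)
Conditions: 3 (1.3 equiv), (Ph3P)AuNTf2 (1 mol %), THF, 0 °C to rt; then 8, PdCl2(PPh3)2 (3 mol %), CuI (5 mol %), Et3N, rt; then KOt-Bu (3 equiv), 18-crown-6 (10 mol %), t-BuOH, 50 °C
Reagents that add atoms: none
Why: Proposed new method: three known events are merged in one flask – 5-endo-dig cyclodehydration of a 3-alkyne-1,2-diol by a cationic monovalent gold complex (3 is symmetrical, so either alkyne gives the same 3-ethynylfuran 9), Sonogashira coupling of 9 with Z iodide 8 with retention, and base-mediated 5-exo-dig addition of the allylic alkoxide of 10 to the alkyne followed by prototropic aromatisation – so that both furan rings and the CH2 bridge arise in one operation without a new stereocentre; the closest known reaction types are the gold-catalysed furan synthesis from alkynediols and the base-mediated cycloisomerisation of (Z)-2-en-4-yn-1-ols to 2-alkylfurans.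

**Step 4**
Reactants: 11 2-(furan-3-ylmethyl)-4-(pent-3-yn-1-yl)furan; 12 (E)-1,2-dichloroethene
Product: 15 4-[(3E,5E)-6-chloro-4-methylhexa-3,5-dien-1-yl]-2-(furan-3-ylmethyl)furan, via alkenylzirconocene chloride 13 (not isolated), via alkenylzinc chloride 14 (not isolated)
Conditions: Cp2Zr(H)Cl (2 equiv), THF, 50 °C; then 12 (10 equiv), ZnCl2, Pd(PPh3)4 (5 mol %), rt
Reagents that add atoms: none
Why: Syn-hydrozirconation of the methylalkyne, equilibrated by excess hydride to the isomer with zirconium on the methyl-bearing carbon, then transmetalation to zinc and Negishi coupling with retention at both carbons fix the 3E and 5E double bonds; the large excess of 12 enforces mono-coupling and consumes leftover Zr–H.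

**Step 5**
Reactants: 15 4-[(3E,5E)-6-chloro-4-methylhexa-3,5-dien-1-yl]-2-(furan-3-ylmethyl)furan; 16 propyne
Product: 17 2-(furan-3-ylmethyl)-4-[(3E,5E)-4-methylnona-3,5-dien-7-yn-1-yl]furan
Conditions: 16 (excess), PdCl2(PhCN)2 (5 mol %), CuI (10 mol %), piperidine, rt
Reagents that add atoms: none
Why: Sonogashira coupling of the (E)-1-chlorodiene in piperidine, a known reaction of alkenyl chlorides, proceeds with retention and installs the propynyl group needed for the last trisubstituted alkene.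

**Step 6**
Reactants: 17 2-(furan-3-ylmethyl)-4-[(3E,5E)-4-methylnona-3,5-dien-7-yn-1-yl]furan
Product: 19 2-(furan-3-ylmethyl)-4-[(3E,5E,7E)-8-iodo-4-methylnona-3,5,7-trien-1-yl]furan, via trienylzirconocene chloride 18 (not isolated)
Conditions: Cp2Zr(H)Cl (1.5 equiv), THF, rt; then I2, −20 °C
Reagents that add atoms: iodine, II
Why: Syn-hydrozirconation of the conjugated methylalkyne is expected to place zirconium on the less hindered methyl-bearing carbon (by analogy with aryl methyl alkynes), and iodinolysis with retention then gives the 7E iodide.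

**Step 7**
Reactants: 19 2-(furan-3-ylmethyl)-4-[(3E,5E,7E)-8-iodo-4-methylnona-3,5,7-trien-1-yl]furan; 20 methyl (2S)-oxirane-2-carboxylate; 21 propanoic anhydride
Product: 25 methyl (2S,4E,6E,8E)-11-[5-(furan-3-ylmethyl)furan-3-yl]-4,8-dimethyl-2-(propanoyloxy)undeca-4,6,8-trienoate, via trienyllithium 22 (not isolated), via trienylmagnesium bromide 23 (not isolated), via bromomagnesium alkoxide 24 (not isolated)
Conditions: t-BuLi (2.05 equiv), Et2O, −78 °C; MgBr2·OEt2; CuBr·SMe2 (10 mol %), 20 (1.3 equiv), THF, −78 to −40 °C; then 21, DMAP, −40 to 0 °C; aq NH4Cl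
Reagents that add atoms: none
Why: Iodine–lithium exchange with retention, transmetalation to magnesium and copper-catalysed SN2 opening of the glycidate at its CH2 carbon (the 2S centre of 20 is not touched and becomes the 2S carbinol centre) are followed by O-acylation of the magnesium alkoxide in the flask.

**Step 8**
Reactants: 25 methyl (2S,4E,6E,8E)-11-[5-(furan-3-ylmethyl)furan-3-yl]-4,8-dimethyl-2-(propanoyloxy)undeca-4,6,8-trienoate
Product: 26 (5S)-5-{(2E,4E,6E)-9-[5-(furan-3-ylmethyl)furan-3-yl]-2,6-dimethylnona-2,4,6-trien-1-yl}-4-hydroxy-3-methylfuran-2(5H)-one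
Conditions: LiN(SiMe3)2 (2.5 equiv), THF, −78 °C to rt; then cold 1 M HCl
Reagents that add atoms: none
Why: Dieckmann (intramolecular Claisen) condensation of the propanoate enolate onto the methyl ester at low temperature closes the 3-methyltetronic acid; the C5 stereocentre lies outside the reacting atoms and is retained.

**Compound list**
1 | ethyl 2-hydroxyacetate (ethyl glycolate) | CCOC(=O)CO | starting material
2 | ethynylmagnesium bromide | C#C[Mg]Br | starting material
3 | 2-ethynylbut-3-yne-1,2-diol | OCC(O)(C#C)C#C | intermediate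
4 | prop-2-yn-1-ol | OCC#C | starting material
5 | 5-bromopent-2-yne | CC#CCCBr | starting material
6 | pent-3-yn-1-ylmagnesium bromide | CC#CCC[Mg]Br | intermediate
7 | bromomagnesium (2Z)-3-(bromomagnesio)-2-(pent-3-yn-1-yl)prop-2-en-1-olate (alkenylmagnesium alkoxide) | Br[Mg]OC/C(CCC#CC)=C\[Mg]Br | intermediate
8 | (2Z)-2-(iodomethylidene)hept-5-yn-1-ol | OC/C(CCC#CC)=C\I | intermediate
9 | 3-ethynylfuran | C#Cc1ccoc1 | intermediate
10 | (2Z)-2-[3-(furan-3-yl)prop-2-yn-1-ylidene]hept-5-yn-1-ol (Z-enynol) | OC/C(CCC#CC)=C\C#Cc1ccoc1 | intermediate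
11 | 2-(furan-3-ylmethyl)-4-(pent-3-yn-1-yl)furan | CC#CCCc1coc(Cc2ccoc2)c1 | intermediate
12 | (E)-1,2-dichloroethene | Cl/C=C/Cl | starting material
13 | chlorobis(cyclopentadienyl){(2E)-5-[5-(furan-3-ylmethyl)furan-3-yl]pent-2-en-2-yl}zirconium (alkenylzirconocene chloride) | Cl[Zr](C1C=CC=C1)(C1C=CC=C1)/C(C)=C/CCc1coc(Cc2ccoc2)c1 | intermediate
14 | chloro{(2E)-5-[5-(furan-3-ylmethyl)furan-3-yl]pent-2-en-2-yl}zinc (alkenylzinc chloride) | Cl[Zn]/C(C)=C/CCc1coc(Cc2ccoc2)c1 | intermediate
15 | 4-[(3E,5E)-6-chloro-4-methylhexa-3,5-dien-1-yl]-2-(furan-3-ylmethyl)furan | Cl/C=C/C(C)=C/CCc1coc(Cc2ccoc2)c1 | intermediate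
16 | propyne | CC#C | starting material
17 | 2-(furan-3-ylmethyl)-4-[(3E,5E)-4-methylnona-3,5-dien-7-yn-1-yl]furan | CC#C/C=C/C(C)=C/CCc1coc(Cc2ccoc2)c1 | intermediate
18 | chlorobis(cyclopentadienyl){(2E,4E,6E)-9-[5-(furan-3-ylmethyl)furan-3-yl]-6-methylnona-2,4,6-trien-2-yl}zirconium (trienylzirconocene chloride) | Cl[Zr](C1C=CC=C1)(C1C=CC=C1)/C(C)=C/C=C/C(C)=C/CCc1coc(Cc2ccoc2)c1 | intermediate
19 | 2-(furan-3-ylmethyl)-4-[(3E,5E,7E)-8-iodo-4-methylnona-3,5,7-trien-1-yl]furan | I/C(C)=C/C=C/C(C)=C/CCc1coc(Cc2ccoc2)c1 | intermediate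
20 | methyl (2S)-oxirane-2-carboxylate (methyl (S)-glycidate) | COC(=O)[C@@H]1CO1 | starting material
21 | propanoic anhydride | CCC(=O)OC(=O)CC | starting material
22 | {(2Z,4E,6E)-9-[5-(furan-3-ylmethyl)furan-3-yl]-6-methylnona-2,4,6-trien-2-yl}lithium (trienyllithium; Li trans to C4, the Z label arises only because Li ranks below CH3) | [Li]/C(C)=C/C=C/C(C)=C/CCc1coc(Cc2ccoc2)c1 | intermediate
23 | bromo{(2E,4E,6E)-9-[5-(furan-3-ylmethyl)furan-3-yl]-6-methylnona-2,4,6-trien-2-yl}magnesium (trienylmagnesium bromide) | Br[Mg]/C(C)=C/C=C/C(C)=C/CCc1coc(Cc2ccoc2)c1 | intermediate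
24 | bromomagnesium alkoxide of methyl (2S,4E,6E,8E)-11-[5-(furan-3-ylmethyl)furan-3-yl]-2-hydroxy-4,8-dimethylundeca-4,6,8-trienoate | COC(=O)[C@@H](O[Mg]Br)C/C(C)=C/C=C/C(C)=C/CCc1coc(Cc2ccoc2)c1 | intermediate
25 | methyl (2S,4E,6E,8E)-11-[5-(furan-3-ylmethyl)furan-3-yl]-4,8-dimethyl-2-(propanoyloxy)undeca-4,6,8-trienoate | COC(=O)[C@@H](OC(=O)CC)C/C(C)=C/C=C/C(C)=C/CCc1coc(Cc2ccoc2)c1 | intermediate
26 | (5S)-5-{(2E,4E,6E)-9-[5-(furan-3-ylmethyl)furan-3-yl]-2,6-dimethylnona-2,4,6-trien-1-yl}-4-hydroxy-3-methylfuran-2(5H)-one | CC1=C(O)[C@H](C/C(C)=C/C=C/C(C)=C/CCc2coc(Cc3ccoc3)c2)OC1=O | target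

**Totals**
Total step count: 8. Longest linear sequence: 7 steps (steps 2 to 8, from 4 and 5); step 1 is a one-step side branch.

**Steps most likely to fail, with fallbacks**

Step 3 (three catalytic events in one flask). The fallback sets out from 3 and 8 and comes back at 11. Iodide 8 is first coupled with a threefold excess of the symmetrical diyne 3 (PdCl2(PPh3)2, CuI, Et3N, THF, rt; the excess suppresses double coupling) to give the isolable acyclic triol (5Z)-2-ethynyl-6-(hydroxymethyl)undec-5-ene-3,9-diyne-1,2-diol F1. A single cationic monovalent gold catalyst, (Ph3P)AuNTf2 in THF at rt, then closes both furans of F1 in one operation and gives 11. The closures are 5-exo-dig attack of the allylic hydroxyl on the enyne and 5-endo-dig cyclodehydration of the alkynediol.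

Step 6 (regiochemistry of hydrozirconation on the conjugated methylalkyne). The fallback sets out from 15 and comes back at 25. The alkenyl-nucleophile/epoxide logic is replaced by an allylic electrophile whose geometry is fixed by syn-carbometalation. Alcohol 4 undergoes zirconium-catalysed methylalumination (AlMe3, Cp2ZrCl2, CH2Cl2) and, in the same flask, palladium-catalysed coupling with chloride 15 (ZnCl2, Pd(P(t-Bu)3)2, THF). This gives the trienol (2E,4E,6E)-9-[5-(furan-3-ylmethyl)furan-3-yl]-2,6-dimethylnona-2,4,6-trien-1-ol F2. CBr4/PPh3 converts it into the allylic bromide 4-[(3E,5E,7E)-9-bromo-4,8-dimethylnona-3,5,7-trien-1-yl]-2-(furan-3-ylmethyl)furan F3. The sodium enolate (NaN(SiMe3)2, THF, −78 °C) of (4R)-4-benzyl-3-{[tert-butyl(dimethyl)silyl]oxyacetyl}-1,3-oxazolidin-2-one is alkylated with F3 anti to the benzyl group of the chelated Z-enolate. This sets the 2S centre and gives the imide (4R)-4-benzyl-3-[(2S,4E,6E,8E)-2-{[tert-butyl(dimethyl)silyl]oxy}-11-[5-(furan-3-ylmethyl)furan-3-yl]-4,8-dimethylundeca-4,6,8-trienoyl]-1,3-oxazolidin-2-one F4. MeOMgBr in MeOH removes the auxiliary to give the silyl ether ester methyl (2S,4E,6E,8E)-2-{[tert-butyl(dimethyl)silyl]oxy}-11-[5-(furan-3-ylmethyl)furan-3-yl]-4,8-dimethylundeca-4,6,8-trienoate F5. HF·pyridine frees the hydroxy ester methyl (2S,4E,6E,8E)-11-[5-(furan-3-ylmethyl)furan-3-yl]-2-hydroxy-4,8-dimethylundeca-4,6,8-trienoate F6, and acylation with 21/DMAP gives 25.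

Step 7 (late trienyl organometallic opening an ester-bearing epoxide). The fallback sets out from 11 and comes back at 25. The epoxide opening is moved to a small dienyl unit that can be used in excess, and the bond between the two trisubstituted-alkene halves is made last. Dichloroethene 12 and propyne 16 are coupled (Pd(PPh3)4, CuI, piperidine) to (1E)-1-chloropent-1-en-3-yne F7. Hydrozirconation/iodination (Cp2Zr(H)Cl; I2) gives (1E,3E)-1-chloro-4-iodopenta-1,3-diene F8. The lithium–magnesium–copper sequence of step 7 with 20 and 21 then gives methyl (2S,4E,6E)-7-chloro-4-methyl-2-(propanoyloxy)hepta-4,6-dienoate F9. Alkyne 11 is converted by hydrozirconation/iodination into 2-(furan-3-ylmethyl)-4-[(3E)-4-iodopent-3-en-1-yl]furan F10. Its alkenylzinc reagent (t-BuLi; ZnCl2) undergoes Negishi coupling with F9 (Pd(P(t-Bu)3)2, THF) to give 25.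

**Further compounds**
F1 | step 3 | (5Z)-2-ethynyl-6-(hydroxymethyl)undec-5-ene-3,9-diyne-1,2-diol (racemic at C2; the centre is lost on aromatisation) | OC/C(CCC#CC)=C\C#CC(O)(CO)C#C
F2 | step 6 | (2E,4E,6E)-9-[5-(furan-3-ylmethyl)furan-3-yl]-2,6-dimethylnona-2,4,6-trien-1-ol | OC/C(C)=C/C=C/C(C)=C/CCc1coc(Cc2ccoc2)c1
F3 | step 6 | 4-[(3E,5E,7E)-9-bromo-4,8-dimethylnona-3,5,7-trien-1-yl]-2-(furan-3-ylmethyl)furan | BrC/C(C)=C/C=C/C(C)=C/CCc1coc(Cc2ccoc2)c1
F4 | step 6 | (4R)-4-benzyl-3-[(2S,4E,6E,8E)-2-{[tert-butyl(dimethyl)silyl]oxy}-11-[5-(furan-3-ylmethyl)furan-3-yl]-4,8-dimethylundeca-4,6,8-trienoyl]-1,3-oxazolidin-2-one | O=C1OC[C@@H](Cc2ccccc2)N1C(=O)[C@@H](O[Si](C)(C)C(C)(C)C)C/C(C)=C/C=C/C(C)=C/CCc1coc(Cc2ccoc2)c1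
F5 | step 6 | methyl (2S,4E,6E,8E)-2-{[tert-butyl(dimethyl)silyl]oxy}-11-[5-(furan-3-ylmethyl)furan-3-yl]-4,8-dimethylundeca-4,6,8-trienoate | COC(=O)[C@@H](O[Si](C)(C)C(C)(C)C)C/C(C)=C/C=C/C(C)=C/CCc1coc(Cc2ccoc2)c1
F6 | step 6 | methyl (2S,4E,6E,8E)-11-[5-(furan-3-ylmethyl)furan-3-yl]-2-hydroxy-4,8-dimethylundeca-4,6,8-trienoate | COC(=O)[C@@H](O)C/C(C)=C/C=C/C(C)=C/CCc1coc(Cc2ccoc2)c1
F7 | step 7 | (1E)-1-chloropent-1-en-3-yne | CC#C/C=C/Cl
F8 | step 7 | (1E,3E)-1-chloro-4-iodopenta-1,3-diene | I/C(C)=C/C=C/Cl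
F9 | step 7 | methyl (2S,4E,6E)-7-chloro-4-methyl-2-(propanoyloxy)hepta-4,6-dienoate | COC(=O)[C@@H](OC(=O)CC)C/C(C)=C/C=C/Cl
F10 | step 7 | 2-(furan-3-ylmethyl)-4-[(3E)-4-iodopent-3-en-1-yl]furan | I/C(C)=C/CCc1coc(Cc2ccoc2)c1
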